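**Retrosynthetic overview**
1. Numbering: ring C1–C10 (C1=C2, C3=O, C4(CH3)=C5, C6–O, C7, C8–O, C9H2, C10(CH3)OH), lactone O6–C12(=O)–C11(=C13H2)–C7, tiglate on O8. The strategy rests on this: C1–C2–C3 and C8–C9–C10 are the alkyne arm and the enol-ether arm of a 1,5-enyne as soon as C3 and C8 are bonded, and that bond closes a cyclohexene C3–C4=C5–C6–C7–C8, the carvone skeleton.
2. Late disconnections: γ-lactone (oxidative lactonisation of the O6/O12 diol), O8 tiglate, C8 carbinol (hydroxyl-directed reduction of the C8 ketone).
3. Key disconnection: C1–C10, by anionic alkynyl oxy-Cope ring expansion of a 1-ethynylcyclohex-2-enol. O8 and the enol oxygen O10 are tied in one spiro di-tert-butylsilylene ring, which fixes the enol ether as C9=C10 with Z geometry, holds O10 next to O8, and leaves no free O8 alkoxide that could strip a silyl group from the enol ether.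
4. Precursor from (S)-carvone: C12 chlorination and aryl ether, C8 allylation then hydroxylation, C6 γ-hydroxylation and Mitsunobu inversion, Wacker oxidation, silylene closure, ethynyl addition.
5. Ring order: cyclohexene (from carvone) → spiro dioxasilin (temporary) → ten-membered ring (step 11) → γ-lactone (step 16).

Key step: step 11

Remark: the open (1Z)-10-hydroxy-3-ketone drawn for the target is taken as the target although it can close reversibly to its 3,10-hemiketal; the same is assumed for compounds 21 to 28.

Step 1
Reactants: 1 (S)-carvone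
Product: 2 (S)-10-chlorocarvone
Conditions: Ca(OCl)2, CO2 (solid), CH2Cl2/H2O, 0 °C
Reagents that add atoms: calcium hypochlorite, [Ca+2].[O-]Cl.[O-]Cl
Why: Ene-type allylic chlorination by HOCl made in the flask should attack only the electron-rich 1,1-disubstituted alkene, leaving the enone and the C7 stereocentre untouched.

Step 2
Reactants: 2 (S)-10-chlorocarvone; 3 4-methoxyphenol
Product: 4 O12 4-methoxyphenyl ether of 10-hydroxycarvone
Conditions: K2CO3, NaI (cat.), acetone, reflux
Reagents that add atoms: 4-methoxyphenol 3, COc1ccc(O)cc1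
Why: Williamson ether synthesis on the allylic chloride with a phenoxide under carbonate conditions, which are too weakly basic to form the carvone dienolate, should give an O12 ether that tolerates amide bases, Grignard reagents and divalent palladium.

Step 3
Reactants: 4 O12 aryl ether; 5 allyl bromide
Product: 7 8-allyl ketone (allyl trans to the C7 side chain), via lithium enolate 6 (not isolated)
Conditions: LiN(iPr)2, THF, −78 °C; then 5, −78 → −20 °C
Reagents that add atoms: allyl bromide 5, C=CCBr; LiN(iPr)2, [Li+].CC(C)[N-]C(C)C (lithium of 6 only)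
Why: Kinetic deprotonation at the C8 methylene and enolate alkylation should place the allyl group trans to the C7 side chain, but C8 is re-enolised in step 4 so this configuration is not critical.

Step 4
Reactants: 7 8-allyl ketone
Product: 9 8-allyl-8-hydroxy ketone (O8 trans and allyl cis to the C7 side chain), via potassium enolate 8 (not isolated)
Conditions: KN(SiMe3)2, THF, −78 °C; 2-(phenylsulfonyl)-3-phenyloxaziridine, −78 °C; AcOH quench
Reagents that add atoms: 2-(phenylsulfonyl)-3-phenyloxaziridine, O=S(=O)(c1ccccc1)N1OC1c1ccccc1; KN(SiMe3)2, [K+].C[Si](C)(C)[N-][Si](C)(C)C (potassium of 8 only)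
Why: Enolate hydroxylation with an N-sulfonyloxaziridine should occur on the face of the tetrasubstituted C3=C8 enolate opposite the adjacent C7 side chain, which sets C8 with O8 trans and the allyl group cis to that side chain.

Step 5
Reactants: 9 8-allyl-8-hydroxy ketone
Product: 10 bis(trimethylsilyl) compound (3-silyloxy-3,5-diene and O8 silyl ether)
Conditions: Me3SiOTf, Et3N, CH2Cl2, 0 °C; used crude
Reagents that add atoms: trimethylsilyl trifluoromethanesulfonate, C[Si](C)(C)OS(=O)(=O)C(F)(F)F
Why: Silyl triflate/amine silylation caps the tertiary hydroxyl and, because C8 is now quaternary, soft enolisation can only remove a C6 proton, which should give the extended silyl dienol ether.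

Step 6
Reactants: 10 bis(trimethylsilyl) compound
Product: 12 6,8-dihydroxy enone (6-OH trans to the C7 side chain), via silyloxy epoxide 11 (not isolated)
Conditions: dimethyldioxirane, acetone/CH2Cl2, −78 → −20 °C; then citric acid (cat.), MeOH, 0 °C
Reagents that add atoms: dimethyldioxirane, CC1(C)OO1
Why: Vinylogous Rubottom oxidation should epoxidise the terminal C5=C6 bond of the dienol ether (C4 is shielded by its methyl group, the other alkenes are less electron-rich) anti to the C7 side chain, and methanolysis opens the epoxide to the γ-hydroxy enone and frees O8.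

Step 7
Reactants: 12 6,8-dihydroxy enone; 3 4-methoxyphenol
Product: 13 6-(4-methoxyphenoxy)-8-hydroxy enone (O6 cis to the C7 side chain)
Conditions: 3, PPh3, diisopropyl azodicarboxylate, toluene, 0 °C → rt
Reagents that add atoms: 4-methoxyphenol 3, COc1ccc(O)cc1
Why: Mitsunobu etherification should invert C6 by SN2 displacement (no anti β-hydrogen for elimination, the tertiary O8 hydroxyl is inert), giving O6 cis to the C7 side chain as the target requires and protecting it in the same operation.

Step 8
Reactants: 13 6-(4-methoxyphenoxy)-8-hydroxy enone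
Product: 14 8-(2-oxopropyl) compound (β-hydroxy methyl ketone)
Conditions: PdCl2 (cat.), CuCl (cat.), O2 (1 atm), DMF/H2O, rt
Reagents that add atoms: water, O (carbonyl oxygen; O2 is the terminal oxidant)
Why: Wacker oxidation should convert only the monosubstituted terminal alkene into the methyl ketone with Markovnikov selectivity, the 1,1-disubstituted alkene and the enone being far slower.

Step 9
Reactants: 14 β-hydroxy methyl ketone
Product: 15 spiro silylene ketone (C8 is the spiro atom of a 2,2-di-tert-butyl-6-methyl-4H-1,3,2-dioxasilin: O8–Si–O10 and C9=C10)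
Conditions: tBu2Si(OTf)2, Et3N, CH2Cl2, 0 °C → rt
Reagents that add atoms: di-tert-butylsilyl bis(trifluoromethanesulfonate), CC(C)(C)[Si](OS(=O)(=O)C(F)(F)F)(OS(=O)(=O)C(F)(F)F)C(C)(C)C
Why: O-silylation of the tertiary hydroxyl and silyl triflate/amine enolisation of the methyl ketone by the same silicon atom should close the six-membered silylene, in which the enol ether must be Z (O10 cis to C8) and the endocyclic C9=C10 isomer is the thermodynamic one under the equilibrating ammonium triflate.

Step 10
Reactants: 15 spiro silylene ketone; 16 ethynylmagnesium bromide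
Product: 17 1-ethynyl carbinol, the oxy-Cope precursor (drawn C3 epimer: ethynyl cis to O8 and trans to C9)
Conditions: 16, CeCl3, THF, −78 → 0 °C; aqueous NH4Cl
Reagents that add atoms: ethynylmagnesium bromide 16, C#C[Mg]Br
Why: 1,2-Addition of the acetylide to the hindered enone carbonyl (CeCl3 suppresses enolisation) should occur mainly on the face opposite the C9 arm and the C7 side chain, and the minor C3 epimer need not be removed because C3 becomes trigonal in step 11 and both epimers react through the same tether-fixed array.

Step 11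
Reactants: 17 1-ethynyl carbinol
Product: 20 ten-membered (1Z,4Z)-dien-3-one with the 8,10-O-silylene retained (C8=C9 enol ether), via potassium alkoxide 18 (not isolated), via potassium allenolate 19 (not isolated)
Conditions: KN(SiMe3)2, 18-crown-6, THF, −78 → 0 °C; AcOH, −78 °C
Reagents that add atoms: KN(SiMe3)2, [K+].C[Si](C)(C)[N-][Si](C)(C)C (potassium of 18 and 19 only)
Why: Deprotonation gives the C3 potassium alkoxide 18, whose charge weakens the C3–C8 bond so that the alkyne terminus C1 bonds to the enol-ether carbon C10 through a chair-like six-centre array C1–C2–C3–C8–C9–C10; the closest known reaction type is the anionic oxy-Cope rearrangement of 1-alkynyl-2-alkenylcyclohexanols to cyclodecadienones. The ten-membered ring is closed by four-atom ring expansion of the cyclohexene (the new C1–C10 bond replaces the ring bond C3–C8), not by end-to-end cyclisation, and C4=C5 stays Z because it was cis in the six-membered ring. C10 is the only new stereocentre and is set by suprafacial transfer of the C8 configuration across C8–C9=C10: the spiro silylene fixes the Z enol ether and the rotamer with O10 beside O8, so C1 can reach only the face of C10 that gives the required configuration, whichever C3 epimer reacts. The allenolate 19 should then be protonated at C2 from the open side of C1 (syn to its hydrogen, anti to the quaternary C10), which gives the Z C1=C2 enone. The step needs the [3,3] shift to outrun silyl transfer from O10 to the alkoxide and loss of acetylide; the bulky di-tert-butylsilylene, the anti disposition of O3 and O8 in the reactive conformer and the low temperature are what secure this.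

Step 12
Reactants: 20 ten-membered silylene dienone
Product: 21 10-hydroxy-3,8-dione
Conditions: HF·pyridine, pyridine, THF, 0 °C; pH 7 work-up, used directly
Reagents that add atoms: none
Why: Fluoride cleavage of both Si–O bonds (silyl enol ether and tertiary silyl ether) under buffered acidic conditions should release the C8 ketone and the C10 hydroxyl without base, which avoids retro-aldol opening of the β-hydroxy ketone.

Step 13
Reactants: 21 10-hydroxy-3,8-dione
Product: 22 8,10-anti diol
Conditions: Me4NBH(OAc)3, MeCN/AcOH, −30 °C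
Reagents that add atoms: none
Why: Saksena–Evans reduction, in which the C10 hydroxyl binds the borohydride and delivers hydride to the C8 ketone through a chair-like six-membered transition state, should give the 1,3-anti diol (the C8 configuration of the target) and leave the dienone carbonyl, which has no directing hydroxyl in reach, untouched.

Step 14
Reactants: 22 8,10-anti diol; 23 tiglic acid
Product: 25 8-O-tiglate, via mixed anhydride 24 (not isolated)
Conditions: 23, 2,4,6-trichlorobenzoyl chloride, Et3N, THF, rt; then 22, DMAP, toluene, rt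
Reagents that add atoms: tiglic acid 23, C/C=C(\C)C(=O)O; 2,4,6-trichlorobenzoyl chloride, O=C(Cl)c1c(Cl)cc(Cl)cc1Cl (in 24 only)
Why: Yamaguchi esterification should acylate the secondary C8 hydroxyl at the tigloyl carbonyl of the mixed anhydride, the tertiary C10 hydroxyl being too hindered to react and the E geometry of the acid being retained.

Step 15
Reactants: 25 8-O-tiglate
Product: 26 6,12-diol
Conditions: (NH4)2Ce(NO3)6, MeCN/H2O, 0 °C
Reagents that add atoms: none
Why: Oxidative dearylation by tetravalent cerium should convert each 4-methoxyphenyl ether into benzoquinone and the free alcohol with the C6–O and C12–O bonds intact (retention at C6), the electron-poor dienone, the ester and the tertiary alcohol being inert to this one-electron oxidant.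

Step 16
Reactants: 26 6,12-diol
Product: 29 target CNP0135074.2, via aldehyde 27 (not isolated), via lactol 28 (not isolated)
Conditions: TEMPO (cat.), PhI(OAc)2, CH2Cl2, rt
Reagents that add atoms: none
Why: TEMPO/PhI(OAc)2 oxidative lactonisation should oxidise the primary allylic C12 hydroxyl first, the aldehyde being trapped by the cis C6 hydroxyl as the lactol, which is oxidised to the α-methylene γ-lactone faster than the secondary or tertiary hydroxyls react.

**Compound list**
1 | (S)-carvone | CC1=CC[C@@H](CC1=O)C(C)=C | starting material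
2 | (S)-10-chlorocarvone, (5S)-5-(3-chloroprop-1-en-2-yl)-2-methylcyclohex-2-en-1-one | O=C1C(C)=CC[C@H](C(=C)CCl)C1 | intermediate
3 | 4-methoxyphenol | COc1ccc(O)cc1 | starting material
4 | (5S)-5-[3-(4-methoxyphenoxy)prop-1-en-2-yl]-2-methylcyclohex-2-en-1-one | O=C1C(C)=CC[C@H](C(=C)COc2ccc(OC)cc2)C1 | intermediate
5 | allyl bromide | C=CCBr | starting material
6 | lithium enolate of 4 (C3–OLi, C3=C8) | [Li+].[O-]C1=C[C@@H](C(=C)COc2ccc(OC)cc2)CC=C1C | intermediate
7 | 8-allyl ketone (allyl trans to the C7 side chain) | O=C1C(C)=CC[C@H](C(=C)COc2ccc(OC)cc2)[C@H]1CC=C | intermediate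
8 | potassium enolate of 7 (C3–OK, C3=C8) | [K+].[O-]C1=C(CC=C)[C@@H](C(=C)COc2ccc(OC)cc2)CC=C1C | intermediate
9 | 8-allyl-8-hydroxy ketone (O8 trans, allyl cis to the C7 side chain) | O=C1C(C)=CC[C@H](C(=C)COc2ccc(OC)cc2)[C@]1(O)CC=C | intermediate
10 | bis(trimethylsilyl) compound (3-trimethylsilyloxy-3,5-diene, O8 trimethylsilyl ether) | C[Si](C)(C)OC1=C(C)C=C[C@H](C(=C)COc2ccc(OC)cc2)[C@]1(O[Si](C)(C)C)CC=C | intermediate
11 | 5,6-epoxide of 10 (oxygen anti to the C7 side chain) | C[Si](C)(C)OC1=C(C)[C@H]2O[C@H]2[C@H](C(=C)COc3ccc(OC)cc3)[C@]1(O[Si](C)(C)C)CC=C | intermediate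
12 | 6,8-dihydroxy enone (6-OH trans to the C7 side chain) | O=C1C(C)=C[C@@H](O)[C@H](C(=C)COc2ccc(OC)cc2)[C@]1(O)CC=C | intermediate
13 | 6-(4-methoxyphenoxy)-8-hydroxy enone (O6 cis to the C7 side chain) | O=C1C(C)=C[C@H](Oc2ccc(OC)cc2)[C@H](C(=C)COc2ccc(OC)cc2)[C@]1(O)CC=C | intermediate
14 | 8-(2-oxopropyl) compound (β-hydroxy methyl ketone) | O=C1C(C)=C[C@H](Oc2ccc(OC)cc2)[C@H](C(=C)COc2ccc(OC)cc2)[C@]1(O)CC(C)=O | intermediate
15 | spiro silylene ketone (2,2-di-tert-butyl-6-methyl-4H-1,3,2-dioxasilin spiro at C8) | O=C1C(C)=C[C@H](Oc3ccc(OC)cc3)[C@H](C(=C)COc3ccc(OC)cc3)[C@@]12O[Si](C(C)(C)C)(C(C)(C)C)OC(C)=C2 | intermediate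
16 | ethynylmagnesium bromide | C#C[Mg]Br | starting material
17 | 1-ethynyl carbinol, oxy-Cope precursor (ethynyl cis to O8) | C#C[C@@]1(O)C(C)=C[C@H](Oc3ccc(OC)cc3)[C@H](C(=C)COc3ccc(OC)cc3)[C@@]12O[Si](C(C)(C)C)(C(C)(C)C)OC(C)=C2 | intermediate
18 | potassium alkoxide of 17 | [K+].C#C[C@@]1([O-])C(C)=C[C@H](Oc3ccc(OC)cc3)[C@H](C(=C)COc3ccc(OC)cc3)[C@@]12O[Si](C(C)(C)C)(C(C)(C)C)OC(C)=C2 | intermediate
19 | ten-membered potassium allenolate (C1=C2=C3–OK; allene axis set by the shift, not drawn) | [K+].[O-]C1=C=C[C@]2(C)O[Si](C(C)(C)C)(C(C)(C)C)OC(=C2)[C@@H](C(=C)COc3ccc(OC)cc3)[C@@H](Oc3ccc(OC)cc3)/C=C1/C | intermediate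
20 | ten-membered (1Z,4Z)-dien-3-one with 8,10-O-di-tert-butylsilylene (C8=C9 enol ether) | COc1ccc(O[C@H]2/C=C(/C)C(=O)/C=C\[C@]3(C)O[Si](C(C)(C)C)(C(C)(C)C)OC(=C3)[C@H]2C(=C)COc4ccc(OC)cc4)cc1 | intermediate
21 | 10-hydroxy-3,8-dione | COc1ccc(O[C@H]2/C=C(/C)C(=O)/C=C\[C@](C)(O)CC(=O)[C@H]2C(=C)COc3ccc(OC)cc3)cc1 | intermediate
22 | 8,10-anti diol | COc1ccc(O[C@H]2/C=C(/C)C(=O)/C=C\[C@](C)(O)C[C@@H](O)[C@H]2C(=C)COc3ccc(OC)cc3)cc1 | intermediate
23 | tiglic acid | C/C=C(\C)C(=O)O | starting material
24 | tiglic 2,4,6-trichlorobenzoic anhydride | C/C=C(\C)C(=O)OC(=O)c1c(Cl)cc(Cl)cc1Cl | intermediate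
25 | 8-O-tiglate with both 4-methoxyphenyl ethers | COc1ccc(O[C@H]2/C=C(/C)C(=O)/C=C\[C@](C)(O)C[C@@H](OC(=O)/C(C)=C/C)[C@H]2C(=C)COc3ccc(OC)cc3)cc1 | intermediate
26 | 6,12-diol 8-tiglate | O[C@H]1/C=C(/C)C(=O)/C=C\[C@](C)(O)C[C@@H](OC(=O)/C(C)=C/C)[C@H]1C(=C)CO | intermediate
27 | 12-aldehyde | O[C@H]1/C=C(/C)C(=O)/C=C\[C@](C)(O)C[C@@H](OC(=O)/C(C)=C/C)[C@H]1C(=C)C=O | intermediate
28 | lactol (C12 hemiacetal, both anomers) | C=C1C(O)O[C@H]2/C=C(/C)C(=O)/C=C\[C@](C)(O)C[C@@H](OC(=O)/C(C)=C/C)[C@@H]12 | intermediate
29 | CNP0135074.2 | C=C1C(=O)O[C@H]2/C=C(/C)C(=O)/C=C\[C@](C)(O)C[C@@H](OC(=O)/C(C)=C/C)[C@@H]12 | target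

Total step count: 16. Longest linear sequence: 16 steps (1 → 29).

**Steps most likely to fail**

Step 11. The shift may be outrun by transfer of the silylene from the enol oxygen to the C3 alkoxide or by loss of acetylide, or it may stall because the product ring must hold an allene beside two further double bonds. The fallback sets out from 15 and comes back at 20. Vinylmagnesium bromide is added to 15 as in step 10 to give the 1-vinyl carbinol F1. KN(SiMe3)2/18-crown-6 then brings about the anionic oxy-Cope rearrangement of this 1,2-dialkenylcyclohexenol, the best-precedented member of the class and free of the cyclic allene, through the same tether-fixed chair. The C2=C3 enolate is trapped in the flask with PhSeBr to give the 2-phenylselanyl ketone F2. H2O2 in CH2Cl2/pyridine at 0 °C then installs C1=C2 by selenoxide syn-elimination and gives 20; the geometry of that bond would be checked and, if E, corrected by irradiation.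

Step 9. Ring closure may occur by deprotonation at the methyl group and give the exocyclic enol ether, which is not a 1,5-enyne, or the amine may cleave the β-hydroxy ketone by retro-aldol reaction before silylation. The fallback sets out from 14 and comes back at 21. Me3SiCl/NaI/Et3N in MeCN, equilibrating conditions known to favour the more substituted Z enol ether, converts 14 into the open-chain bis(trimethylsilyl) ketone F3. Ethynylmagnesium bromide/CeCl3 gives the carbinol F4, purified to the epimer with ethynyl trans to C9 because without the tether the C10 configuration depends on it. KN(SiMe3)2/18-crown-6 followed by aqueous acid work-up gives the 10-trimethylsilyloxy-3,8-dione F5, and HF·pyridine converts this into 21.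

Step 13. Facial selectivity of hydride delivery may be poor because the ten-membered ring, not the six-membered boron chelate, may decide the conformation, and reversible closure of the C10 hydroxyl onto C3 may slow the directed pathway. The fallback sets out from 21 and comes back at 25. Narasaka–Prasad reduction (Et2BOMe, NaBH4, THF/MeOH, −78 °C; external hydride on the boron chelate) gives the syn diol F6, the C8 epimer of 22. Mitsunobu esterification with tiglic acid 23 (PPh3, diisopropyl azodicarboxylate, toluene) then inverts C8 and gives 25 directly.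

**Further compounds**
F1 | step 11 | 1-vinyl carbinol (vinyl analogue of 17) | C=C[C@@]1(O)C(C)=C[C@H](Oc3ccc(OC)cc3)[C@H](C(=C)COc3ccc(OC)cc3)[C@@]12O[Si](C(C)(C)C)(C(C)(C)C)OC(C)=C2
F2 | step 11 | ten-membered 2-phenylselanyl-3-ketone with 8,10-O-silylene (C2 epimers) | COc1ccc(O[C@H]2/C=C(/C)C(=O)C([Se]c5ccccc5)C[C@]3(C)O[Si](C(C)(C)C)(C(C)(C)C)OC(=C3)[C@H]2C(=C)COc4ccc(OC)cc4)cc1
F3 | step 9 | open-chain bis(trimethylsilyl) ketone (O8 silyl ether, Z C9=C10 silyl enol ether) | O=C1C(C)=C[C@H](Oc2ccc(OC)cc2)[C@H](C(=C)COc2ccc(OC)cc2)[C@]1(O[Si](C)(C)C)/C=C(/C)O[Si](C)(C)C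
F4 | step 9 | 1-ethynyl carbinol of F3 (ethynyl trans to C9) | C#C[C@@]1(O)C(C)=C[C@H](Oc2ccc(OC)cc2)[C@H](C(=C)COc2ccc(OC)cc2)[C@]1(O[Si](C)(C)C)/C=C(/C)O[Si](C)(C)C
F5 | step 9 | 10-trimethylsilyloxy-3,8-dione | COc1ccc(O[C@H]2/C=C(/C)C(=O)/C=C\[C@](C)(O[Si](C)(C)C)CC(=O)[C@H]2C(=C)COc3ccc(OC)cc3)cc1
F6 | step 13 | 8,10-syn diol (C8 epimer of 22) | COc1ccc(O[C@H]2/C=C(/C)C(=O)/C=C\[C@](C)(O)C[C@H](O)[C@H]2C(=C)COc3ccc(OC)cc3)cc1
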